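**Strategy**

Everything rests on reading the C3–C3a bond of the dihydrobenzofuran as the trace of a 1,2-aryl shift. The ester carbon and ring-A carbon C3a are both attached to C3, which is what remains when C4a of a flavanone moves from the carbonyl carbon C4 to C3. One trivalent-iodine oxidation in trimethyl orthoformate thus contracts the pyranone ring to the trans-dihydrofuran, derives C3 from C2 and writes the only methyl ester of the target. Its precursor is a (2S)-5-bromoflavanone whose three phenols are acetates (electron-poor ring B), assembled by enantioselective conjugate arylation of a chromone. The bromine later carries a Heck union with a protected danshensu acrylate before global acidolysis.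

Key step: step 9

Remark on numbering: flavanone intermediates use chroman numbering (O1, C2, C3, C4, C4a, C5–C8, C8a). After the contraction benzofuran numbering applies (old C4a = C3a, old C5 = C4, old C8 = C7).

Assumption: the (R)-configured 4-tert-butyl-2-(pyridin-2-yl)-4,5-dihydrooxazole ligand is taken to give the (2S)-flavanone, by analogy with the sense of induction of this ligand class on cyclic enones. If the sense proves opposite, the enantiomeric ligand is used.

**Route**

Step 1
Reactants: 1 4-bromocatechol
Product: 2 4-bromo-1,2-bis(methoxymethoxy)benzene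
Conditions: MOMCl, i-Pr2NEt, CH2Cl2, 0 °C → rt
Reagents that add atoms: chloromethyl methyl ether, COCCl
Why: Williamson-type O-alkylation of both phenols by the reactive α-chloro ether gives the bis-acetal ether, which later directs the lithiation and is released by acid during chromone closure.

Step 2
Reactants: 2 4-bromo-1,2-bis(methoxymethoxy)benzene
Product: 4 1-[6-bromo-2,3-bis(methoxymethoxy)phenyl]ethan-1-one, via aryllithium 3 (not isolated)
Conditions: LiN(i-Pr)2, THF, −78 °C; then MeC(O)N(OMe)Me, −78 → 0 °C; sat. NH4Cl
Reagents that add atoms: N-methoxy-N-methylacetamide, CC(=O)N(C)OC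
Why: Directed ortho-metalation removes only the proton flanked by the coordinating acetal oxygen and the acidifying bromine (an amide base causes no bromine–lithium exchange, and −78 °C suppresses benzyne formation), and the aryllithium is acylated once through the chelated adduct of the Weinreb ketone synthesis.

Step 3
Reactants: 4 1-[6-bromo-2,3-bis(methoxymethoxy)phenyl]ethan-1-one
Product: 6 5-bromo-8-hydroxy-4H-chromen-4-one, via enaminone 5 (not isolated)
Conditions: Me2NCH(OMe)2 (neat), 110 °C; concentrate; then conc. HCl, MeOH, 50 °C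
Reagents that add atoms: N,N-dimethylformamide dimethyl acetal, COC(OC)N(C)C
Why: Condensation of the methyl ketone with the amide acetal gives the enaminone; acid then cleaves both acetal ethers, and the freed ortho-phenol adds to the enaminone and expels dimethylamine (enaminone chromone synthesis), so ring closure and release of the C8 hydroxyl occur in one pot.

Step 4
Reactants: 6 5-bromo-8-hydroxy-4H-chromen-4-one
Product: 7 5-bromo-4-oxo-4H-chromen-8-yl acetate
Conditions: Ac2O, pyridine, DMAP (cat.), CH2Cl2, rt
Reagents that add atoms: acetic anhydride, CC(=O)OC(C)=O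
Why: DMAP-catalysed O-acetylation of the phenol; the acetate is introduced only now because aryl acetates would not survive the amide acetal used for chromone closure.

Step 5
Reactants: 1 4-bromocatechol
Product: 8 4-bromo-1,2-phenylene diacetate
Conditions: Ac2O, pyridine, rt
Reagents that add atoms: acetic anhydride, CC(=O)OC(C)=O
Why: Exhaustive O-acetylation of the catechol installs the electron-withdrawing groups that ring B must carry through the ring contraction.

Step 6
Reactants: 8 4-bromo-1,2-phenylene diacetate
Product: 9 4-(4,4,5,5-tetramethyl-1,3,2-dioxaborolan-2-yl)-1,2-phenylene diacetate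
Conditions: B2pin2, PdCl2(dppf) (3 mol %), KOAc, 1,4-dioxane, 85 °C
Reagents that add atoms: bis(pinacolato)diboron, CC1(C)OB(OC1(C)C)B1OC(C)(C)C(C)(C)O1
Why: Miyaura borylation (oxidative addition to zerovalent palladium, acetate-assisted transmetalation with the diboron, reductive elimination); anhydrous KOAc leaves the aryl acetates intact.

Step 7
Reactants: 9 4-(4,4,5,5-tetramethyl-1,3,2-dioxaborolan-2-yl)-1,2-phenylene diacetate
Product: 10 (3,4-diacetoxyphenyl)boronic acid
Conditions: NaIO4, 1 M HCl, THF/H2O, rt
Reagents that add atoms: water, O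
Why: The hydrolysis equilibrium of the pinacol ester is driven by periodate cleavage of the released diol to acetone, giving the free boronic acid that the base-free arylation needs; cold dilute acid should spare the aryl acetates.

Step 8
Reactants: 7 5-bromo-4-oxo-4H-chromen-8-yl acetate, 10 (3,4-diacetoxyphenyl)boronic acid
Product: 11 (2S)-8-acetoxy-5-bromo-2-(3,4-diacetoxyphenyl)chroman-4-one
Conditions: Pd(OCOCF3)2 (5 mol %), (R)-4-tert-butyl-2-(pyridin-2-yl)-4,5-dihydrooxazole (6 mol %), NH4PF6 (30 mol %), H2O (5 equiv), ClCH2CH2Cl, 60 °C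
Reagents that add atoms: none
Why: Enantioselective conjugate addition of an arylboronic acid to a chromone under cationic divalent palladium/pyridine-oxazoline catalysis (transmetalation, face-selective insertion of C2=C3 into the aryl–palladium bond, protonolysis of the palladium enolate by water); C2 is set by the chiral ligand, the base-free medium prevents ring opening of the flavanone, and the C5 bromide is inert because zerovalent palladium is not part of the cycle.

Step 9
Reactants: 11 (2S)-8-acetoxy-5-bromo-2-(3,4-diacetoxyphenyl)chroman-4-one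
Product: 14 methyl (2S,3S)-7-acetoxy-4-bromo-2-(3,4-diacetoxyphenyl)-2,3-dihydrobenzofuran-3-carboxylate, via methyl enol ether 12 (not isolated), via iodanyl ketal 13 (not isolated)
Conditions: PhI(OAc)2 (1.3 equiv), conc. H2SO4 (0.2 equiv), HC(OMe)3, 0 °C → rt
Reagents that add atoms: trimethyl orthoformate, COC(OC)OC
Why: Acid and orthoformate turn the C4 ketone into enol ether 12, trivalent iodine adds to C3 on the face trans to the pseudo-equatorial 2-aryl group and methanol captures the oxocarbenium ion to give ketal 13, after which ring-A carbon C4a shifts from C4 to C3 anti-periplanar to the departing iodobenzene and the resulting dimethoxycarbenium ion sheds a methyl group to become the ester. The closest known reaction type is the oxidative 1,2-aryl shift of flavanones and aryl ketones with trivalent iodine or thallium trinitrate in trimethyl orthoformate, which gives methyl trans-2-aryl-2,3-dihydrobenzofuran-3-carboxylates. The five-membered ring O1–C2–C3–C3a–C7a is closed by ring contraction and not by an end-to-end cyclisation: the ipso carbon attacks C3 through a three-membered phenonium bridge (formally 3-exo-tet) while the old C4–C4a bond breaks. The new stereocenter C3 is set by substrate control from C2, since the iodane enters trans to the aryl group and the migration inverts C3, so the ester ends up trans to the aryl group and C2 is never touched, giving (2S,3S). The step needs ring-A rather than ring-B migration and no flavone formation; in the favoured diequatorial conformer the C3–I bond is anti-periplanar to the ring bond C4–C4a but not to the C2–aryl bond, O1 ortho to C4a stabilises the bridge, and the acetates make ring B a poor migrating group and disfavour acid-induced ionisation at C2. Only a catalytic amount of acid in neat orthoformate is used so that the aryl acetates, which shield the catechol from the oxidant, are not methanolysed.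

Step 10
Reactants: 14 methyl (2S,3S)-7-acetoxy-4-bromo-2-(3,4-diacetoxyphenyl)-2,3-dihydrobenzofuran-3-carboxylate
Product: 15 methyl (2S,3S)-4-bromo-2-(3,4-dihydroxyphenyl)-7-hydroxy-2,3-dihydrobenzofuran-3-carboxylate
Conditions: HCl (1.25 M in MeOH), 0 °C → rt, under argon
Reagents that add atoms: none
Why: Acid-catalysed transesterification removes the three aryl acetates as methyl acetate while the C3 methyl ester can only exchange with itself; avoiding base excludes E1cB opening of the dihydrofuran and air oxidation of catecholate, so both stereocenters should persist.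

Step 11
Reactants: 15 methyl (2S,3S)-4-bromo-2-(3,4-dihydroxyphenyl)-7-hydroxy-2,3-dihydrobenzofuran-3-carboxylate
Product: 16 methyl (2S,3S)-4-bromo-2-[3,4-bis(methoxymethoxy)phenyl]-7-(methoxymethoxy)-2,3-dihydrobenzofuran-3-carboxylate
Conditions: MOMCl, i-Pr2NEt, CH2Cl2, 0 °C → rt
Reagents that add atoms: chloromethyl methyl ether, COCCl
Why: O-alkylation of the three phenols under a hindered amine base, too weak to enolise C3, gives acetal ethers that tolerate the Heck conditions and fall to acid at the end.

Step 12
Reactants: 17 (R)-3-(3,4-dihydroxyphenyl)lactic acid (danshensu)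
Product: 18 tert-butyl (R)-3-(3,4-dihydroxyphenyl)-2-hydroxypropanoate
Conditions: Cl3CC(=NH)Ot-Bu, THF, rt
Reagents that add atoms: tert-butyl 2,2,2-trichloroacetimidate, CC(C)(C)OC(=N)C(Cl)(Cl)Cl
Why: The carboxylic acid protonates the imidate and is O-tert-butylated through the ion pair without added catalyst, whereas the phenols and the secondary alcohol would need Lewis acid activation and stay free; the stereocenter is not involved.

Step 13
Reactants: 18 tert-butyl (R)-3-(3,4-dihydroxyphenyl)-2-hydroxypropanoate
Product: 19 tert-butyl (R)-3-[3,4-bis(methoxymethoxy)phenyl]-2-hydroxypropanoate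
Conditions: MOMCl (2.3 equiv), K2CO3, acetone, 0 °C → rt, under argon
Reagents that add atoms: chloromethyl methyl ether, COCCl
Why: Carbonate generates only the phenoxides, which are alkylated by the chloromethyl ether (Williamson-type), while the much less acidic α-hydroxy ester alcohol remains free for the acylation.

Step 14
Reactants: 19 tert-butyl (R)-3-[3,4-bis(methoxymethoxy)phenyl]-2-hydroxypropanoate
Product: 20 tert-butyl (R)-2-(acryloyloxy)-3-[3,4-bis(methoxymethoxy)phenyl]propanoate
Conditions: CH2=CHCOCl, Et3N, CH2Cl2, −20 → 0 °C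
Reagents that add atoms: acryloyl chloride, C=CC(=O)Cl
Why: O-acylation of the secondary alcohol by the acid chloride at low temperature installs the Heck acceptor; the C–O bond at the stereocenter is not broken, so the (R) configuration is retained.

Step 15
Reactants: 16 methyl (2S,3S)-4-bromo-2-[3,4-bis(methoxymethoxy)phenyl]-7-(methoxymethoxy)-2,3-dihydrobenzofuran-3-carboxylate, 20 tert-butyl (R)-2-(acryloyloxy)-3-[3,4-bis(methoxymethoxy)phenyl]propanoate
Product: 21 methyl (2S,3S)-4-[(E)-3-{[(R)-1-tert-butoxy-3-[3,4-bis(methoxymethoxy)phenyl]-1-oxopropan-2-yl]oxy}-3-oxoprop-1-enyl]-2-[3,4-bis(methoxymethoxy)phenyl]-7-(methoxymethoxy)-2,3-dihydrobenzofuran-3-carboxylate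
Conditions: Pd2(dba)3 (2.5 mol %), [HP(t-Bu)3]BF4 (10 mol %), Cy2NMe, 1,4-dioxane, 70 °C
Reagents that add atoms: none
Why: Mizoroki–Heck reaction: the ortho-substituted, electron-rich aryl bromide adds to zerovalent palladium bearing tri-tert-butylphosphine, syn-insertion of the acrylate and syn-β-hydride elimination give the (E)-cinnamate, and the hindered amine only scavenges HBr, so C2, C3 and the danshensu stereocenter are untouched.

Step 16
Reactants: 21 the fully protected coupling product
Product: 22 monomethyl lithospermate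
Conditions: CF3CO2H/CH2Cl2 (1:3), H2O (10 equiv), 0 °C → rt
Reagents that add atoms: none
Why: Acidolysis cleaves the five aryl acetal ethers through oxocarbenium ions and the tert-butyl ester through the tert-butyl cation, while the methyl ester, the cinnamate ester and the free acid are stable to acid at room temperature; water traps the formaldehyde equivalents and the C3 ester disfavours ionisation at C2, so the trans-(2S,3S) ring should persist.

**Compound list**

1 | 4-bromocatechol | Oc1ccc(Br)cc1O | starting material
2 | 4-bromo-1,2-bis(methoxymethoxy)benzene | COCOc1ccc(Br)cc1OCOC | intermediate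
3 | [6-bromo-2,3-bis(methoxymethoxy)phenyl]lithium | COCOc1ccc(Br)c([Li])c1OCOC | intermediate
4 | 1-[6-bromo-2,3-bis(methoxymethoxy)phenyl]ethan-1-one | COCOc1ccc(Br)c(C(C)=O)c1OCOC | intermediate
5 | (E)-1-[6-bromo-2,3-bis(methoxymethoxy)phenyl]-3-(dimethylamino)prop-2-en-1-one | COCOc1ccc(Br)c(C(=O)/C=C/N(C)C)c1OCOC | intermediate
6 | 5-bromo-8-hydroxy-4H-chromen-4-one | O=c1ccoc2c(O)ccc(Br)c12 | intermediate
7 | 5-bromo-4-oxo-4H-chromen-8-yl acetate | CC(=O)Oc1ccc(Br)c2c(=O)ccoc12 | intermediate
8 | 4-bromo-1,2-phenylene diacetate | CC(=O)Oc1ccc(Br)cc1OC(C)=O | intermediate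
9 | 4-(4,4,5,5-tetramethyl-1,3,2-dioxaborolan-2-yl)-1,2-phenylene diacetate | CC(=O)Oc1ccc(B2OC(C)(C)C(C)(C)O2)cc1OC(C)=O | intermediate
10 | (3,4-diacetoxyphenyl)boronic acid | CC(=O)Oc1ccc(B(O)O)cc1OC(C)=O | intermediate
11 | (2S)-8-acetoxy-5-bromo-2-(3,4-diacetoxyphenyl)chroman-4-one | O=C1c2c(Br)ccc(OC(C)=O)c2O[C@@H](C1)c1ccc(OC(C)=O)c(OC(C)=O)c1 | intermediate
12 | (2S)-8-acetoxy-5-bromo-2-(3,4-diacetoxyphenyl)-4-methoxy-2H-chromene | COC1=C[C@@H](c2ccc(OC(C)=O)c(OC(C)=O)c2)Oc2c(OC(C)=O)ccc(Br)c21 | intermediate
13 | 2,3-trans-8-acetoxy-3-[acetoxy(phenyl)-λ3-iodanyl]-5-bromo-2-(3,4-diacetoxyphenyl)-4,4-dimethoxychromane (iodine trans to the aryl group; C2 spatially as in 11, CIP 2R,3R) | COC1(OC)[C@H](I(OC(C)=O)c2ccccc2)[C@@H](c2ccc(OC(C)=O)c(OC(C)=O)c2)Oc2c(OC(C)=O)ccc(Br)c21 | intermediate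
14 | methyl (2S,3S)-7-acetoxy-4-bromo-2-(3,4-diacetoxyphenyl)-2,3-dihydrobenzofuran-3-carboxylate | COC(=O)[C@H]1c2c(Br)ccc(OC(C)=O)c2O[C@@H]1c1ccc(OC(C)=O)c(OC(C)=O)c1 | intermediate
15 | methyl (2S,3S)-4-bromo-2-(3,4-dihydroxyphenyl)-7-hydroxy-2,3-dihydrobenzofuran-3-carboxylate | COC(=O)[C@H]1c2c(Br)ccc(O)c2O[C@@H]1c1ccc(O)c(O)c1 | intermediate
16 | methyl (2S,3S)-4-bromo-2-[3,4-bis(methoxymethoxy)phenyl]-7-(methoxymethoxy)-2,3-dihydrobenzofuran-3-carboxylate | COC(=O)[C@H]1c2c(Br)ccc(OCOC)c2O[C@@H]1c1ccc(OCOC)c(OCOC)c1 | intermediate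
17 | (R)-3-(3,4-dihydroxyphenyl)lactic acid (danshensu) | O[C@H](Cc1ccc(O)c(O)c1)C(=O)O | starting material
18 | tert-butyl (R)-3-(3,4-dihydroxyphenyl)-2-hydroxypropanoate | O[C@H](Cc1ccc(O)c(O)c1)C(=O)OC(C)(C)C | intermediate
19 | tert-butyl (R)-3-[3,4-bis(methoxymethoxy)phenyl]-2-hydroxypropanoate | O[C@H](Cc1ccc(OCOC)c(OCOC)c1)C(=O)OC(C)(C)C | intermediate
20 | tert-butyl (R)-2-(acryloyloxy)-3-[3,4-bis(methoxymethoxy)phenyl]propanoate | C=CC(=O)O[C@H](Cc1ccc(OCOC)c(OCOC)c1)C(=O)OC(C)(C)C | intermediate
21 | methyl (2S,3S)-4-[(E)-3-{[(R)-1-tert-butoxy-3-[3,4-bis(methoxymethoxy)phenyl]-1-oxopropan-2-yl]oxy}-3-oxoprop-1-enyl]-2-[3,4-bis(methoxymethoxy)phenyl]-7-(methoxymethoxy)-2,3-dihydrobenzofuran-3-carboxylate | COC(=O)[C@H]1c2c(/C=C/C(=O)O[C@H](Cc3ccc(OCOC)c(OCOC)c3)C(=O)OC(C)(C)C)ccc(OCOC)c2O[C@@H]1c1ccc(OCOC)c(OCOC)c1 | intermediate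
22 | monomethyl lithospermate | COC(=O)[C@H]1c2c(/C=C/C(=O)O[C@H](Cc3ccc(O)c(O)c3)C(=O)O)ccc(O)c2O[C@@H]1c1ccc(O)c(O)c1 | target

**Step count and risk**

Total step count: 16. Longest linear sequence: 10 steps (steps 1–4, 8–11, 15, 16).

Steps most likely to fail:

Step 9. A competing shift of ring B from C2 to C3 or dehydrogenation to the flavone may take over. Acid methanolysis may strip acetates, after which the freed catechol would be oxidised. Enol ether formation next to the peri bromine may be slow.

Step 8. Facial selectivity may be poor, turnover with the electron-poor boronic acid may be low, or protodeboronation may compete. The fallback replaces asymmetric C–C bond formation by resolution and sets out from 7 and 10. The same arylation with Pd(OCOCF3)2 and achiral 2,2'-bipyridine should give the racemic flavanone F1. Kinetic resolution by asymmetric transfer hydrogenation follows, using RuCl(p-cymene)(TsDPEN) of the configuration matched to the (2R)-ketone, HCO2H/Et3N and EtOAc. It reduces the unwanted enantiomer to the cis-flavan-4-ol F2, which is separated by chromatography. The unreacted (2S)-ketone is 11, where the route is rejoined.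

Step 16. Unmasking may be incomplete, formaldehyde equivalents may alkylate the liberated catechols, or acid may open the ring at C2. The fallback exchanges the acetal ethers for silyl ethers so that the phenols are released by fluoride. It sets out from 15 and 18. TBSCl and imidazole in DMF convert 15 into the tris-silyl ether F3. TBSCl (2.1 equiv) and imidazole in CH2Cl2 at 0 °C convert 18 into the bis-silyl ether F4, which is acylated with acryloyl chloride and Et3N to the acrylate F5. Heck coupling of F3 with F5 under the conditions of step 15 should give the coupled penta-silyl ether F6. CF3CO2H in CH2Cl2 removes the tert-butyl group to give the carboxylic acid F7; partial desilylation at this stage is of no consequence. Et3N·3HF in THF finally frees the phenols, and the fallback arrives at 22.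

Further compounds
F1 | step 8 | racemic 8-acetoxy-5-bromo-2-(3,4-diacetoxyphenyl)chroman-4-one | O=C1CC(Oc2c(OC(C)=O)ccc(Br)c12)c1ccc(OC(C)=O)c(OC(C)=O)c1
F2 | step 8 | (2R,4R)-8-acetoxy-5-bromo-2-(3,4-diacetoxyphenyl)chroman-4-ol (2,4-cis) | O[C@H]1c2c(Br)ccc(OC(C)=O)c2O[C@H](C1)c1ccc(OC(C)=O)c(OC(C)=O)c1
F3 | step 16 | methyl (2S,3S)-4-bromo-2-[3,4-bis(tert-butyldimethylsilyloxy)phenyl]-7-(tert-butyldimethylsilyloxy)-2,3-dihydrobenzofuran-3-carboxylate | COC(=O)[C@H]1c2c(Br)ccc(O[Si](C)(C)C(C)(C)C)c2O[C@@H]1c1ccc(O[Si](C)(C)C(C)(C)C)c(O[Si](C)(C)C(C)(C)C)c1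
F4 | step 16 | tert-butyl (R)-3-[3,4-bis(tert-butyldimethylsilyloxy)phenyl]-2-hydroxypropanoate | O[C@H](Cc1ccc(O[Si](C)(C)C(C)(C)C)c(O[Si](C)(C)C(C)(C)C)c1)C(=O)OC(C)(C)C
F5 | step 16 | tert-butyl (R)-2-(acryloyloxy)-3-[3,4-bis(tert-butyldimethylsilyloxy)phenyl]propanoate | C=CC(=O)O[C@H](Cc1ccc(O[Si](C)(C)C(C)(C)C)c(O[Si](C)(C)C(C)(C)C)c1)C(=O)OC(C)(C)C
F6 | step 16 | penta-silyl ether tert-butyl ester of monomethyl lithospermate | COC(=O)[C@H]1c2c(/C=C/C(=O)O[C@H](Cc3ccc(O[Si](C)(C)C(C)(C)C)c(O[Si](C)(C)C(C)(C)C)c3)C(=O)OC(C)(C)C)ccc(O[Si](C)(C)C(C)(C)C)c2O[C@@H]1c1ccc(O[Si](C)(C)C(C)(C)C)c(O[Si](C)(C)C(C)(C)C)c1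
F7 | step 16 | penta-silyl ether of monomethyl lithospermate (free carboxylic acid) | COC(=O)[C@H]1c2c(/C=C/C(=O)O[C@H](Cc3ccc(O[Si](C)(C)C(C)(C)C)c(O[Si](C)(C)C(C)(C)C)c3)C(=O)O)ccc(O[Si](C)(C)C(C)(C)C)c2O[C@@H]1c1ccc(O[Si](C)(C)C(C)(C)C)c(O[Si](C)(C)C(C)(C)C)c1
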